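## Retrosynthetic overview

- Lactone ring (closed last): the C3 benzylic alcohol attacks an ortho methyl ester; the γ-hydroxy ketone is released from a 2-methoxyoxolane ketal in the same acid treatment.
- Benzene ring (built first): Alder–Rickert sequence, a [4+2] cycloaddition of a 4-silyloxy-2-ynoate with 1-methoxy-3-silyloxycyclohexa-1,3-diene, then retro-[4+2] loss of ethene. This places OMe ortho and OH para to the ester carbon.
- Ynoate: α-silyloxy ester → aldehyde → terminal alkyne (one-carbon homologation) → C-carboxylation.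
- C3 stereocentre: methyl (S)-glycidate opened at CH2 by a copper-catalysed Grignard reagent. Side-chain carbinol: (S)-γ-valerolactone opened once by 8-chlorooctylmagnesium bromide.

## Route

Step 1
Reactants: 1 1-bromo-8-chlorooctane; 2 (5S)-5-methyloxolan-2-one [(S)-γ-valerolactone]
Product: 5 (5S)-2-(8-chlorooctyl)-2-methoxy-5-methyloxolane (both C2 epimers), via Grignard reagent 3 (not isolated), via hydroxy ketone 4 (not isolated)
Conditions: Mg, THF, 30 °C; add to 2 (1.2 equiv), THF, −78 °C; then HCl in MeOH (1.3 equiv), −78 °C → rt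
Reagents that add atoms: methanol (CO)
Why: Mg inserts selectively into C–Br, the Grignard reagent adds once to the lactone because the magnesium hemiketalate is stable at −78 °C (nucleophilic acyl addition), and acidic methanol closes the γ-hydroxy ketone to its cyclic methyl ketal (Fischer-type ketalization) without touching the (S)-carbinol bought with 2.

Step 2
Reactants: 5 (5S)-2-(8-chlorooctyl)-2-methoxy-5-methyloxolane; 6 methyl (2S)-oxirane-2-carboxylate [methyl (S)-glycidate]
Product: 8 methyl (2S)-2-hydroxy-11-[(5S)-2-methoxy-5-methyloxolan-2-yl]undecanoate, via Grignard reagent 7 (not isolated)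
Conditions: 5, Mg (I2-activated), THF, reflux; then 6, CuI (10 mol %), THF, −40 → −10 °C; H2O quench
Reagents that add atoms: none
Why: Copper-catalysed SN2 opening of the glycidic ester at its unsubstituted CH2 (cuprate epoxide opening) outruns ester attack at low temperature and breaks no bond at C2, so the bought (S) centre becomes the (2S)-α-hydroxy ester.

Step 3
Reactants: 8 methyl (2S)-2-hydroxy-11-[(5S)-2-methoxy-5-methyloxolan-2-yl]undecanoate
Product: 9 methyl (2S)-2-[(tert-butyldimethylsilyl)oxy]-11-[(5S)-2-methoxy-5-methyloxolan-2-yl]undecanoate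
Conditions: TBSCl, imidazole, DMF, rt
Reagents that add atoms: tert-butyldimethylsilyl chloride (CC(C)(C)[Si](C)(C)Cl)
Why: Standard O-silylation of the secondary alcohol under non-acidic conditions protects it for the hydride and organolithium steps and leaves the ketal and the stereocentre untouched.

Step 4
Reactants: 9 methyl (2S)-2-[(tert-butyldimethylsilyl)oxy]-11-[(5S)-2-methoxy-5-methyloxolan-2-yl]undecanoate
Product: 11 tert-butyl({(3S)-12-[(5S)-2-methoxy-5-methyloxolan-2-yl]dodec-1-yn-3-yl}oxy)dimethylsilane, via aldehyde 10 (not isolated)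
Conditions: i-Bu2AlH (1.1 equiv), CH2Cl2, −78 °C; then MeOH, K2CO3, dimethyl (1-diazo-2-oxopropyl)phosphonate, −78 °C → rt
Reagents that add atoms: dimethyl (1-diazo-2-oxopropyl)phosphonate (CC(=O)C(=[N+]=[N-])P(=O)(OC)OC)
Why: Half-reduction of the α-silyloxy ester through a chelated aluminium hemiacetal followed in the same pot by Ohira–Bestmann (Seyferth–Gilbert) homologation gives the terminal alkyne, and the mild carbonate base keeps the α-silyloxy centre (S).

Step 5
Reactants: 11 tert-butyl({(3S)-12-[(5S)-2-methoxy-5-methyloxolan-2-yl]dodec-1-yn-3-yl}oxy)dimethylsilane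
Product: 13 methyl (4S)-4-[(tert-butyldimethylsilyl)oxy]-13-[(5S)-2-methoxy-5-methyloxolan-2-yl]tridec-2-ynoate, via lithium acetylide 12 (not isolated)
Conditions: n-BuLi, THF, −78 °C; then ClCO2Me, −78 → 0 °C
Reagents that add atoms: methyl chloroformate (COC(=O)Cl)
Why: Deprotonation of the terminal alkyne and C-acylation of the acetylide with the chloroformate gives the electron-poor ynoate dienophile with no change at the propargylic centre.

Step 6
Reactants: 14 3-methoxycyclohex-2-en-1-one
Product: 16 1-methoxy-3-[(trimethylsilyl)oxy]cyclohexa-1,3-diene, via lithium dienolate 15 (not isolated)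
Conditions: LiN(i-Pr)2, THF, −78 °C; then Me3SiCl, −78 °C → rt; distil
Reagents that add atoms: chlorotrimethylsilane (C[Si](C)(C)Cl)
Why: Kinetic α′-deprotonation of the vinylogous ester and O-silylation (silyl enol ether formation) gives the cross-conjugated diene whose termini are the OMe-bearing carbon and an unsubstituted CH.

Step 7
Reactants: 13 methyl (4S)-4-[(tert-butyldimethylsilyl)oxy]-13-[(5S)-2-methoxy-5-methyloxolan-2-yl]tridec-2-ynoate; 16 1-methoxy-3-[(trimethylsilyl)oxy]cyclohexa-1,3-diene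
Product: 20 (3S)-5-hydroxy-3-[(13S)-13-hydroxy-10-oxotetradecyl]-7-methoxy-2-benzofuran-1(3H)-one, via bicyclooctadiene adduct 17 (not isolated), via silylated benzoate 18 (not isolated), via seco hydroxy ester 19 (not isolated)
Conditions: 16 (3 equiv), neat, BHT (cat.), sealed tube, 150 °C; then 48% aq. HF, MeCN/THF, 0 °C → rt
Reagents that add atoms: water (O)
Why: In this Alder–Rickert reaction both donor groups make the unsubstituted diene terminus bond to the ynoate β-carbon in the Diels–Alder [4+2] step and retro-Diels–Alder loss of ethene gives the benzoate with OMe ortho and silyloxy para to the ester, after which aqueous HF removes both silyl groups and the ketal and the freed benzylic alcohol lactonizes by acyl substitution with retention, so C3 keeps the (S) configuration of 6 and C13′ that of 2.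

## Compound list

1 | 1-bromo-8-chlorooctane | ClCCCCCCCCBr | starting material
2 | (5S)-5-methyloxolan-2-one [(S)-γ-valerolactone] | C[C@H]1CCC(=O)O1 | starting material
3 | (8-chlorooctyl)magnesium bromide | ClCCCCCCCC[Mg]Br | intermediate
4 | (2S)-13-chloro-2-hydroxytridecan-5-one | C[C@H](O)CCC(=O)CCCCCCCCCl | intermediate
5 | (5S)-2-(8-chlorooctyl)-2-methoxy-5-methyloxolane (both C2 epimers) | COC1(CCCCCCCCCl)CC[C@H](C)O1 | intermediate
6 | methyl (2S)-oxirane-2-carboxylate [methyl (S)-glycidate] | COC(=O)[C@@H]1CO1 | starting material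
7 | {8-[(5S)-2-methoxy-5-methyloxolan-2-yl]octyl}magnesium chloride | COC1(CCCCCCCC[Mg]Cl)CC[C@H](C)O1 | intermediate
8 | methyl (2S)-2-hydroxy-11-[(5S)-2-methoxy-5-methyloxolan-2-yl]undecanoate | COC(=O)[C@@H](O)CCCCCCCCCC1(OC)CC[C@H](C)O1 | intermediate
9 | methyl (2S)-2-[(tert-butyldimethylsilyl)oxy]-11-[(5S)-2-methoxy-5-methyloxolan-2-yl]undecanoate | COC(=O)[C@@H](O[Si](C)(C)C(C)(C)C)CCCCCCCCCC1(OC)CC[C@H](C)O1 | intermediate
10 | (2S)-2-[(tert-butyldimethylsilyl)oxy]-11-[(5S)-2-methoxy-5-methyloxolan-2-yl]undecanal | O=C[C@@H](O[Si](C)(C)C(C)(C)C)CCCCCCCCCC1(OC)CC[C@H](C)O1 | intermediate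
11 | tert-butyl({(3S)-12-[(5S)-2-methoxy-5-methyloxolan-2-yl]dodec-1-yn-3-yl}oxy)dimethylsilane | C#C[C@@H](O[Si](C)(C)C(C)(C)C)CCCCCCCCCC1(OC)CC[C@H](C)O1 | intermediate
12 | lithium (3S)-3-[(tert-butyldimethylsilyl)oxy]-12-[(5S)-2-methoxy-5-methyloxolan-2-yl]dodec-1-yn-1-ide | [Li]C#C[C@@H](O[Si](C)(C)C(C)(C)C)CCCCCCCCCC1(OC)CC[C@H](C)O1 | intermediate
13 | methyl (4S)-4-[(tert-butyldimethylsilyl)oxy]-13-[(5S)-2-methoxy-5-methyloxolan-2-yl]tridec-2-ynoate | COC(=O)C#C[C@@H](O[Si](C)(C)C(C)(C)C)CCCCCCCCCC1(OC)CC[C@H](C)O1 | intermediate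
14 | 3-methoxycyclohex-2-en-1-one | COC1=CC(=O)CCC1 | starting material
15 | lithium 5-methoxycyclohexa-1,5-dien-1-olate | [Li+].[O-]C1=CCCC(OC)=C1 | intermediate
16 | 1-methoxy-3-[(trimethylsilyl)oxy]cyclohexa-1,3-diene | COC1=CC(O[Si](C)(C)C)=CCC1 | intermediate
17 | methyl 3-{(1S)-1-[(tert-butyldimethylsilyl)oxy]-10-[(5S)-2-methoxy-5-methyloxolan-2-yl]decyl}-1-methoxy-5-[(trimethylsilyl)oxy]bicyclo[2.2.2]octa-2,5-diene-2-carboxylate (bridgehead diastereomers) | COC(=O)C1=C([C@@H](O[Si](C)(C)C(C)(C)C)CCCCCCCCCC2(OC)CC[C@H](C)O2)C3CCC1(OC)C=C3O[Si](C)(C)C | intermediate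
18 | methyl 2-{(1S)-1-[(tert-butyldimethylsilyl)oxy]-10-[(5S)-2-methoxy-5-methyloxolan-2-yl]decyl}-6-methoxy-4-[(trimethylsilyl)oxy]benzoate | COC(=O)c1c(OC)cc(O[Si](C)(C)C)cc1[C@@H](O[Si](C)(C)C(C)(C)C)CCCCCCCCCC1(OC)CC[C@H](C)O1 | intermediate
19 | methyl 2-[(1S,14S)-1,14-dihydroxy-11-oxopentadecyl]-4-hydroxy-6-methoxybenzoate | COC(=O)c1c(OC)cc(O)cc1[C@@H](O)CCCCCCCCCC(=O)CC[C@H](C)O | intermediate
20 | (3S)-5-hydroxy-3-[(13S)-13-hydroxy-10-oxotetradecyl]-7-methoxy-2-benzofuran-1(3H)-one | COc1cc(O)cc2c1C(=O)O[C@H]2CCCCCCCCCC(=O)CC[C@H](C)O | target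

## Step count and risks

Total steps: 7. Longest linear sequence: 6 (steps 1, 2, 3, 4, 5, 7); step 6 is a one-step side branch.

**Step 1.** The risk is a second addition of Grignard reagent 3 to the lactone (diol formation) or incomplete ketalization. The fallback sets out from 2 and comes back at 4. Aminolysis of 2 with MeNHOMe·HCl/AlMe3 (CH2Cl2, 0 °C → rt) gives (4S)-4-hydroxy-N-methoxy-N-methylpentanamide F1. Grignard reagent 3 (2.2 equiv, THF, 0 °C) then adds only once, because the chelated tetrahedral adduct survives until work-up, and releases hydroxy ketone 4. This is ketalized with HCl/MeOH to 5 as before.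

**Step 4.** The risk is over-reduction of the ester, or epimerization of α-silyloxy aldehyde 10 in the basic one-pot homologation. The fallback sets out from 9 and comes back at 12. LiBH4 (THF) reduces 9 to (2S)-2-[(tert-butyldimethylsilyl)oxy]-11-[(5S)-2-methoxy-5-methyloxolan-2-yl]undecan-1-ol F2. Dess–Martin periodinane buffered with NaHCO3 gives 10, which is converted at once with CBr4/PPh3/Et3N (CH2Cl2, 0 °C) into tert-butyl({(3S)-1,1-dibromo-12-[(5S)-2-methoxy-5-methyloxolan-2-yl]dodec-1-en-3-yl}oxy)dimethylsilane F3. n-BuLi (2.1 equiv, THF, −78 °C) turns F3 directly into lithium acetylide 12 (Corey–Fuchs), which is trapped with ClCO2Me to give 13.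

**Step 7.** The risk is that adduct 17 does not shed ethene cleanly at 150 °C, or that the ketal or ynoate degrades at that temperature. The fallback sets out from 13 and comes back at 18. 1,1-Dimethoxyethene is acetylated (AcCl, Et3N) to 4,4-dimethoxybut-3-en-2-one F4, which is O-silylated (LiN(i-Pr)2, Me3SiCl, THF, −78 °C) to 1,1-dimethoxy-3-[(trimethylsilyl)oxy]buta-1,3-diene F5. F5 and 13 in toluene at 90 °C undergo the same regioselective [4+2] cycloaddition to give methyl 2-{(1S)-1-[(tert-butyldimethylsilyl)oxy]-10-[(5S)-2-methoxy-5-methyloxolan-2-yl]decyl}-6,6-dimethoxy-4-[(trimethylsilyl)oxy]cyclohexa-1,4-diene-1-carboxylate F6. F6 aromatizes by loss of methanol, with no cycloreversion needed, to 18, and the HF treatment of step 7 completes the synthesis.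

## Further compounds

F1 | step 1 | (4S)-4-hydroxy-N-methoxy-N-methylpentanamide | C[C@H](O)CCC(=O)N(C)OC
F2 | step 4 | (2S)-2-[(tert-butyldimethylsilyl)oxy]-11-[(5S)-2-methoxy-5-methyloxolan-2-yl]undecan-1-ol | OC[C@@H](O[Si](C)(C)C(C)(C)C)CCCCCCCCCC1(OC)CC[C@H](C)O1
F3 | step 4 | tert-butyl({(3S)-1,1-dibromo-12-[(5S)-2-methoxy-5-methyloxolan-2-yl]dodec-1-en-3-yl}oxy)dimethylsilane | BrC(Br)=C[C@@H](O[Si](C)(C)C(C)(C)C)CCCCCCCCCC1(OC)CC[C@H](C)O1
F4 | step 7 | 4,4-dimethoxybut-3-en-2-one | CC(=O)C=C(OC)OC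
F5 | step 7 | 1,1-dimethoxy-3-[(trimethylsilyl)oxy]buta-1,3-diene | COC(OC)=CC(=C)O[Si](C)(C)C
F6 | step 7 | methyl 2-{(1S)-1-[(tert-butyldimethylsilyl)oxy]-10-[(5S)-2-methoxy-5-methyloxolan-2-yl]decyl}-6,6-dimethoxy-4-[(trimethylsilyl)oxy]cyclohexa-1,4-diene-1-carboxylate | COC(=O)C1=C([C@@H](O[Si](C)(C)C(C)(C)C)CCCCCCCCCC2(OC)CC[C@H](C)O2)CC(O[Si](C)(C)C)=CC1(OC)OC
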